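**Retrosynthetic overview**
1. Target 10 comes from its 5-O-methyl ether 9. The methyl group peri to the C4 carbonyl is removed last under chelation control.
2. Ring C of 9 is opened at the O1–C2 bond. This gives α-methoxychalcone 6, which is made in the same flask from ketone 4 (ring A, C4, C3, 3-OMe) and aldehyde 5 (ring B, C2).
3. Ketone 4 comes from 1,2,3,5-tetramethoxybenzene 1 and methoxyacetyl chloride 2. Acylation with ortho-demethylation frees exactly the oxygen that becomes O1.
4. Ring order: rings A and B are bought. Ring C is the only ring formed, and it is closed by the C–O bond.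

Assumption: the target SMILES has no stereocentre and no stereogenic double bond, so the compound is achiral and needs no enantiocontrol. Compounds 1, 2 and 5 are taken as catalogue chemicals.

**Step 1**
Reactants: 1 1,2,3,5-tetramethoxybenzene; 2 methoxyacetyl chloride
Product: 4 1-(2-hydroxy-3,4,6-trimethoxyphenyl)-2-methoxyethan-1-one, via pentamethoxy ketone 3 (not isolated)
Conditions: AlCl3 (2.5 equiv), Et2O, 0 °C to reflux, 12 h; then ice/2 M HCl
Reagents that add atoms: none
Why: Friedel–Crafts acylation at the only kind of free ring position of this very electron-rich arene gives 3, and AlCl3 held between the new carbonyl and the buttressed, out-of-plane 2-methoxy group then cleaves that ether selectively (chelation-assisted ortho-demethylation, well established for the acetyl chloride analogue), with no stereocentre formed.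

**Step 2**
Reactants: 4 1-(2-hydroxy-3,4,6-trimethoxyphenyl)-2-methoxyethan-1-one; 5 5-hydroxy-2-methoxybenzaldehyde
Product: 9 5'-hydroxy-3,5,7,8,2'-pentamethoxyflavone, via alpha-methoxychalcone 6 (not isolated), via 3-methoxyflavanone 7 (not isolated), via 3-iodo-3-methoxyflavanone 8 (not isolated)
Conditions: pyrrolidine (0.5 equiv), DMSO, 80 °C, 8 h; then I2 (20 mol %), 130 °C, 6 h
Reagents that add atoms: none
Why: Proposed new method: an amine/iodine co-catalysed condensative oxidative oxa-annulation of an α-methoxy ketone, in which pyrrolidine turns 5 into an iminium ion that the enol of 4 attacks (Mannich addition, then loss of pyrrolidine) to give (Z)-chalcone 6, the 2'-phenolate adds 6-endo to the β-carbon and forms the key O1–C2 bond of ring C (oxa-Michael, helped by the 6'-methoxy group that twists the chalcone towards the flavanone), the electron-rich 3-methoxy enol of 7 is iodinated at C3 to 8, and 8 loses HI through a methoxy-stabilised cation to give the pyranone 9 while DMSO re-oxidises HI to I2, so the transient centres at C2 and C3 are erased; the closest known reaction types are the pyrrolidine/I2/DMSO domino aldol–oxa-Michael–dehydrogenation of 2'-hydroxyacetophenones (methyl ketones) to 3-unsubstituted flavones and the I2/DMSO oxidative cyclisation of 2'-hydroxychalcones, neither shown for ω-alkoxy ketones that must deliver a tetrasubstituted C2=C3 enol ether.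

**Step 3**
Reactants: 9 5'-hydroxy-3,5,7,8,2'-pentamethoxyflavone
Product: 10 5,5'-dihydroxy-3,7,8,2'-tetramethoxyflavone
Conditions: BCl3 (3.0 equiv, 1 M in CH2Cl2), CH2Cl2, −78 °C to 0 °C, 2 h; then ice-water
Reagents that add atoms: none
Why: Chelation-controlled Lewis-acid demethylation, in which BCl3 binds the C4 carbonyl and the peri 5-methoxy oxygen in a six-membered chelate so that chloride removes only that methyl group, while the 7-, 8- and 2'-methoxy groups (no chelate) and the 3-methoxy group (only a strained five-membered chelate) survive at or below 0 °C and the cold, non-protic conditions exclude Wessely–Moser isomerisation.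

**Compound list**
1 | 1,2,3,5-tetramethoxybenzene | COc1cc(OC)c(OC)c(OC)c1 | starting material
2 | methoxyacetyl chloride | COCC(=O)Cl | starting material
3 | 2-methoxy-1-(2,3,4,6-tetramethoxyphenyl)ethan-1-one (not isolated) | COCC(=O)c1c(OC)cc(OC)c(OC)c1OC | intermediate
4 | 1-(2-hydroxy-3,4,6-trimethoxyphenyl)-2-methoxyethan-1-one | COCC(=O)c1c(OC)cc(OC)c(OC)c1O | intermediate
5 | 5-hydroxy-2-methoxybenzaldehyde | COc1ccc(O)cc1C=O | starting material
6 | (Z)-1-(2-hydroxy-3,4,6-trimethoxyphenyl)-3-(5-hydroxy-2-methoxyphenyl)-2-methoxyprop-2-en-1-one (not isolated) | COc1ccc(O)cc1/C=C(\OC)C(=O)c1c(OC)cc(OC)c(OC)c1O | intermediate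
7 | 2-(5-hydroxy-2-methoxyphenyl)-3,5,7,8-tetramethoxychroman-4-one (not isolated; racemic cis/trans mixture) | COc1ccc(O)cc1C1Oc2c(OC)c(OC)cc(OC)c2C(=O)C1OC | intermediate
8 | 2-(5-hydroxy-2-methoxyphenyl)-3-iodo-3,5,7,8-tetramethoxychroman-4-one (not isolated; racemic mixture of diastereomers) | COc1ccc(O)cc1C1Oc2c(OC)c(OC)cc(OC)c2C(=O)C1(I)OC | intermediate
9 | 2-(5-hydroxy-2-methoxyphenyl)-3,5,7,8-tetramethoxy-4H-chromen-4-one (5'-hydroxy-3,5,7,8,2'-pentamethoxyflavone) | COc1ccc(O)cc1-c1oc2c(OC)c(OC)cc(OC)c2c(=O)c1OC | intermediate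
10 | 5-hydroxy-2-(5-hydroxy-2-methoxyphenyl)-3,7,8-trimethoxy-4H-chromen-4-one (5,5'-dihydroxy-3,7,8,2'-tetramethoxyflavone; achiral) | COc1ccc(O)cc1-c1oc2c(OC)c(OC)cc(O)c2c(=O)c1OC | target

**Total step count:** 3. **Longest linear sequence:** 3 (1 → 4 → 9 → 10).

**Steps most likely to fail**

Step 2 (the proposed new annulation).
- Risks:
  - The condensation of the hindered α-methoxy ketone may be slow.
  - Iodonium activation of 6 may cause 5-exo attack at the methoxy-bearing carbon and give benzofuranones.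
  - Compound 8 may hydrolyse to the flavonol.
  - Ring iodination may consume the catalyst.
- Fallback: known Baker–Venkataraman chemistry. It sets out from 4, with 5 as the source of ring B, and comes back to the route at 9.
- Aldehyde 5 is benzylated (BnBr, K2CO3, DMF) to 5-(benzyloxy)-2-methoxybenzaldehyde F1. Pinnick oxidation (NaClO2, NaH2PO4, 2-methyl-2-butene, t-BuOH–H2O) then gives 5-(benzyloxy)-2-methoxybenzoic acid F2.
- F2 is esterified with the phenol of 4 (EDC·HCl, DMAP, CH2Cl2) to 3,5,6-trimethoxy-2-(methoxyacetyl)phenyl 5-(benzyloxy)-2-methoxybenzoate F3.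
- KOH in pyridine at 50 °C moves the aroyl group from oxygen to carbon. The product is 1-[5-(benzyloxy)-2-methoxyphenyl]-3-(2-hydroxy-3,4,6-trimethoxyphenyl)-2-methoxypropane-1,3-dione F4.
- AcOH with catalytic H2SO4 at 60 °C closes ring C by cyclodehydration to 2-[5-(benzyloxy)-2-methoxyphenyl]-3,5,7,8-tetramethoxy-4H-chromen-4-one F5.
- Hydrogenolysis (H2, 10% Pd/C, EtOAc–MeOH) gives 9.

Step 1.
- Risks:
  - The methoxyacetyl cation may decarbonylate to a methoxymethyl cation and alkylate instead of acylate.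
  - A second demethylation may occur.
- Fallback: reversed polarity. It sets out from 1 and comes back at 4.
- n-BuLi in THF at 0 °C lithiates 1 at the position flanked by two methoxy groups to give (2,3,4,6-tetramethoxyphenyl)lithium F6.
- F6 is acylated with the Weinreb amide N,2-dimethoxy-N-methylacetamide, and NH4Cl work-up gives 3, which is now isolated.
- A separate treatment with AlCl3 (1.5 equiv, Et2O–CH2Cl2, rt) removes the buttressed 2-O-methyl group and gives 4.

Step 3.
- Risk: the 3- or 8-methoxy group may be cleaved together with the 5-methoxy group.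
- Fallback: oxidative demethylation and re-methylation in place of Lewis-acid cleavage. It sets out from 9 and comes back at 10.
- Compound 9 is acetylated (Ac2O, pyridine) to 4-methoxy-3-(3,5,7,8-tetramethoxy-4-oxo-4H-chromen-2-yl)phenyl acetate F7.
- (NH4)2Ce(NO3)6 in MeCN–H2O at 0 °C oxidises the para-related 5,8-dimethoxy pair to the quinone 3-(3,7-dimethoxy-4,5,8-trioxo-5,8-dihydro-4H-chromen-2-yl)-4-methoxyphenyl acetate F8.
- Na2S2O4 reduces F8 to 3-(5,8-dihydroxy-3,7-dimethoxy-4-oxo-4H-chromen-2-yl)-4-methoxyphenyl acetate F9.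
- Me2SO4 (1.0 equiv) and K2CO3 in acetone methylate only the non-chelated 8-OH. The product is 3-(5-hydroxy-3,7,8-trimethoxy-4-oxo-4H-chromen-2-yl)-4-methoxyphenyl acetate F10.
- K2CO3 in MeOH removes the acetate to give 10.

**Further compounds**
F1 | step 2 | 5-(benzyloxy)-2-methoxybenzaldehyde | COc1ccc(OCc2ccccc2)cc1C=O
F2 | step 2 | 5-(benzyloxy)-2-methoxybenzoic acid | COc1ccc(OCc2ccccc2)cc1C(=O)O
F3 | step 2 | 3,5,6-trimethoxy-2-(methoxyacetyl)phenyl 5-(benzyloxy)-2-methoxybenzoate | COCC(=O)c1c(OC)cc(OC)c(OC)c1OC(=O)c1cc(OCc2ccccc2)ccc1OC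
F4 | step 2 | 1-[5-(benzyloxy)-2-methoxyphenyl]-3-(2-hydroxy-3,4,6-trimethoxyphenyl)-2-methoxypropane-1,3-dione (racemic, enolisable) | COc1ccc(OCc2ccccc2)cc1C(=O)C(OC)C(=O)c1c(OC)cc(OC)c(OC)c1O
F5 | step 2 | 2-[5-(benzyloxy)-2-methoxyphenyl]-3,5,7,8-tetramethoxy-4H-chromen-4-one | COc1ccc(OCc2ccccc2)cc1-c1oc2c(OC)c(OC)cc(OC)c2c(=O)c1OC
F6 | step 1 | (2,3,4,6-tetramethoxyphenyl)lithium | [Li]c1c(OC)cc(OC)c(OC)c1OC
F7 | step 3 | 4-methoxy-3-(3,5,7,8-tetramethoxy-4-oxo-4H-chromen-2-yl)phenyl acetate | COc1ccc(OC(C)=O)cc1-c1oc2c(OC)c(OC)cc(OC)c2c(=O)c1OC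
F8 | step 3 | 3-(3,7-dimethoxy-4,5,8-trioxo-5,8-dihydro-4H-chromen-2-yl)-4-methoxyphenyl acetate | COc1ccc(OC(C)=O)cc1C1=C(OC)C(=O)C2=C(O1)C(=O)C(OC)=CC2=O
F9 | step 3 | 3-(5,8-dihydroxy-3,7-dimethoxy-4-oxo-4H-chromen-2-yl)-4-methoxyphenyl acetate | COc1ccc(OC(C)=O)cc1-c1oc2c(O)c(OC)cc(O)c2c(=O)c1OC
F10 | step 3 | 3-(5-hydroxy-3,7,8-trimethoxy-4-oxo-4H-chromen-2-yl)-4-methoxyphenyl acetate | COc1ccc(OC(C)=O)cc1-c1oc2c(OC)c(OC)cc(O)c2c(=O)c1OC
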